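| flask | substrate | reagent | catalyst | temperature | remark | time |
|---|---|---|---|---|---|---|
| violet | 14 mM | 2 equiv | 1.9 mol% | −30 °C | run made earlier |  |
| blue | 14 mM | 4.5 equiv | 1.9 mol% | 12 °C | run made earlier |  |
| green | 28 mM | 3 equiv | 1.9 mol% | −30 °C | run made earlier |  |
| gamma | 14 mM | 3.00 equiv | 1.9 mol% | −25 °C |  | 4.0 h |
| delta | 14 mM | 3.00 equiv | 1.9 mol% | 50 °C |  | 4.0 h |
| alpha | 14 mM | 3.00 equiv | 1.9 mol% | 0 °C |  | 4.0 h |
| epsilon | 14 mM | 3.00 equiv | 1.9 mol% | 25 °C |  | 4.0 h |

violet run (percent of the substrate charged)

| time / h | target / % | substrate / % |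
|---|---|---|
| 0.500 | 17 | 79 |
| 1.00 | 28 | 67 |
| 1.33 | 33 | 63 |
| 2.00 | 44 | 49 |
| 2.50 | 46 | 42 |

blue run (percent of the substrate charged)

| time / min | target / % | substrate / % |
|---|---|---|
| 5.00 | 46 | 23 |
| 10.0 | 48 | 13 |
| 12.0 | 45 | 11 |
| 20.0 | 36 | 14 |
| 25.0 | 32 | 11 |

green run (percent of the substrate charged)

| time / h | target / % | substrate / % |
|---|---|---|
| 0.500 | 40 | 53 |
| 1.00 | 58 | 32 |
| 1.33 | 66 | 23 |
| 2.00 | 71 | 13 |
| 2.50 | 73 | 11 |

(scatter of a reading: 1.5 percentage points)



- the flask with the highest amount of target, in percent of the substrate charged ("all alike" if they lie within 1.5 percentage points) (gamma / delta / alpha / epsilon / all alike)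
- final target, as a percentage of the substrate charged, in gamma
- final target, as a percentage of the substrate charged, in delta
- final target, as a percentage of the substrate charged, in alpha
- final target, as a percentage of the substrate charged, in epsilon

At late times the blue run loses target: from 10.0 min to 25.0 min target falls from 48 % to 32 % and substrate goes from 13 % to 11 %. Read as a first-order decay, that is 1.62 h⁻¹ at 12 °C.

The green run gives the cold end. Its first reading shows 40 % of target against 47.0 % of substrate consumed, so a reading of 14.9 % of the consumed substrate went elsewhere, taken here as a direct share. Between 1.33 h and 2.50 h, target plus substrate drops by 5 percentage points. Taking off that direct share leaves a loss of target of 0.0395 h⁻¹, a rough reading. The green run holds twice the catalyst per litre of the flasks charged at 14 mM. If catalyst carries this loss, which is then pseudo-first-order in target, and reagent plays no part in it, the value at 14 mM is 0.0198 h⁻¹. The two points give a slope of 7280 K.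

The quantity to carry is the lifetime count: the loss constant at the flask's temperature times the time it stands. For gamma it is 0.144. For alpha it is 2.11, for epsilon 19.7, and for delta 130. Target that stands from the start of a count, with no new target made, keeps exp(−count) of itself. Taking the green run's late substrate as the ceiling on conversion, and all target as standing from the start, this estimate gives gamma 65.6 % and alpha about 9.14 %. The next run is therefore gamma: charges and time stay, and the temperature stays cold, since its count is below the others.

The forecast names gamma, with 66 % there, 9 % in alpha, 0.3 % in epsilon and 0 % in delta, on the ground that “Target also decays after substrate stops”.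

The flask that ends highest is gamma, at 67.6 % of target beside 20.4 % of isomer of the product; alpha gives 12.5 %, epsilon 1.58 %, delta 1.25 %.

    substrate + reagent ⇌ target (K = 36.3 M⁻¹, k = 0.156 M⁻¹ s⁻¹, Ea = 40.0 kJ mol⁻¹, ΔH = −21.0 kJ mol⁻¹)
    substrate + reagent ⇌ isomer of the product (K = 2150 M⁻¹, k = 0.0864 M⁻¹ s⁻¹, Ea = 53.0 kJ mol⁻¹, ΔH = −19.0 kJ mol⁻¹)
    target + catalyst ⇌ isomer of the product + catalyst, rate k3*[catalyst]*[target] forward; the back reaction follows from the equilibrium constant (k = 0.824 M⁻¹ s⁻¹, Ea = 53.0 kJ mol⁻¹)
    2 reagent → homo dimer (k = 0.00112 M⁻¹ s⁻¹, Ea = 71.0 kJ mol⁻¹)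
    (constants at 25 °C)

Gamma's count, run on from 4.0 h to 40.0 h, comes to 1.30 and would take 67.6 % of target down to 18.4 %; gamma holds 28.5 %. Alpha's count from 2.00 h to 4.00 h is 1.06, which takes 27.2 % to 9.47 %, and alpha's target stands at 12.5 %.

The numbers in the tables stem from a simulated flask for substances that don't exist, noise included.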